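**Retrosynthetic overview**

1. The feruloyl ester C–O bond is cut last (O-acetylferuloyl chloride plus the primary alcohol), and the C3=C4 alkene is traced back to the saturated chroman (DDQ dehydrogenation).
2. Ring B (the pyran) is opened at O1–C2 and C3–C4. Benzylic C4 sits on C4a, ortho to the phenolic O1 on C8a, so C4=C4a–C8a=O1 is an ortho-quinone methide, and C3–C2(CH3)(CH2OH) is methallyl alcohol.
3. The quinone methide comes from a salicyl alcohol, made from 2,4-dihydroxybenzaldehyde by C5 acetylation and reduction of the aldehyde only.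
4. Ring A (the benzene ring) is bought. Ring B is the only ring formed, in step 3, together with the single stereocentre C2 (R, as read from the target SMILES).

Key step: step 3

Assumption: the sense of induction of the chiral acid in step 3 cannot be predicted from precedent; the (R)-acid is written, and its (S)-enantiomer would be used instead if that is the one that delivers the (2R)-chroman.

**Route**

Step 1
Reactants: 1 2,4-dihydroxybenzaldehyde
Product: 2 5-acetyl-2,4-dihydroxybenzaldehyde
Conditions: AcOH (1.5 equiv), BF3·OEt2 (as medium), 90 °C; then aq. NaOAc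
Reagents that add atoms: acetic acid, CC(=O)O
Why: Friedel–Crafts (Fries-type) C-acylation of a resorcinol: C5 is ortho to the 4-OH, para to the 2-OH and unhindered, whereas C3 is flanked by both hydroxyls, so the acetyl group should enter C5 as in the formation of 4,6-diacylresorcinols, and the non-enolisable aldehyde should survive.

Step 2
Reactants: 2 5-acetyl-2,4-dihydroxybenzaldehyde
Product: 3 1-[2,4-dihydroxy-5-(hydroxymethyl)phenyl]ethanone
Conditions: NaBH4 (1.0 equiv), THF/MeOH, −20 °C; then aq. NH4Cl
Reagents that add atoms: none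
Why: Chemoselective borohydride reduction: the formyl group is far more electrophilic than the hydrogen-bonded, phenol-conjugated aryl methyl ketone, so at low temperature only the aldehyde should be reduced, and the mild quench avoids acid-triggered self-condensation of the salicyl alcohol.

Step 3
Reactants: 3 1-[2,4-dihydroxy-5-(hydroxymethyl)phenyl]ethanone; 4 methallyl alcohol (2-methylprop-2-en-1-ol)
Product: 6 (R)-1-[7-hydroxy-2-(hydroxymethyl)-2-methylchroman-6-yl]ethanone, via ortho-quinone methide 5 (not isolated)
Conditions: (R)-TRIP [(R)-3,3'-bis(2,4,6-triisopropylphenyl)-1,1'-binaphthyl-2,2'-diyl hydrogen phosphate] (10 mol %), 4 (5 equiv), 5 Å molecular sieves, PhCF3, 50 °C, 3 added in portions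
Reagents that add atoms: none
Why: Proposed new method: the acid ionises the benzylic C–OH of 3 (assisted by the ortho and para hydroxyls) to the acetyl-activated ortho-quinone methide 5, whose exocyclic CH2 is attacked by the CH2 terminus of 4 (C3–C4) while the quinone methide oxygen closes onto the methyl-bearing carbon (O1–C2) in an asynchronous inverse-demand oxa-[4+2] cycloaddition. The closest known reactions are chiral phosphoric acid-catalysed [4+2] additions of ortho-quinone methides to styrenes and racemic thermal or acid-mediated trapping by unactivated alkenes; enantiocontrol with a 1,1-dialkyl alkene is the unproven part. Ring B is closed intermolecularly by this [4+2] event, with O1–C2 forming second as a six-membered closure onto the developing tertiary cation. The C2 stereocentre is controlled by the catalyst: its P–OH hydrogen-bonds the quinone methide carbonyl and its P=O accepts the allylic OH of 4, so that a single alkene face is presented inside the 2,4,6-triisopropylphenyl pocket. The step needs regioselectivity (oxygen to the tertiary carbon, secured by the Markovnikov polarisation of the alkene), C- over O-alkylation by 4 (benzyl ether formation is reversible under the acid) and suppression of self-condensation of 3 (portionwise addition, excess 4, arene deactivated by the acetyl group).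

Step 4
Reactants: 7 ferulic acid
Product: 8 (E)-3-(4-acetoxy-3-methoxyphenyl)prop-2-enoic acid (O-acetylferulic acid)
Conditions: Ac2O, pyridine, rt; then H2O
Reagents that add atoms: acetic anhydride, CC(=O)OC(C)=O
Why: Acetylation of the phenol by acyl transfer in pyridine; any mixed anhydride formed at the carboxyl group is hydrolysed in the aqueous work-up and the E-alkene is untouched.

Step 5
Reactants: 8 (E)-3-(4-acetoxy-3-methoxyphenyl)prop-2-enoic acid; 6 (R)-1-[7-hydroxy-2-(hydroxymethyl)-2-methylchroman-6-yl]ethanone
Product: 10 [(2R)-6-acetyl-7-hydroxy-2-methyl-3,4-dihydro-2H-chromen-2-yl]methyl (E)-3-(4-acetoxy-3-methoxyphenyl)prop-2-enoate, via acid chloride 9 (not isolated)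
Conditions: (COCl)2, cat. DMF, CH2Cl2, 0 °C to rt, concentrate; then 6, pyridine (1.5 equiv), CH2Cl2, 0 °C to rt
Reagents that add atoms: none
Why: Acid chloride esterification: with one equivalent of acylating agent and only a weak base, the primary alcohol should be acylated in preference to the C7 phenol, which is locked in a hydrogen bond to the C6 acetyl carbonyl; any aryl ester formed there would be cleaved again in step 7.

Step 6
Reactants: 10 [(2R)-6-acetyl-7-hydroxy-2-methyl-3,4-dihydro-2H-chromen-2-yl]methyl (E)-3-(4-acetoxy-3-methoxyphenyl)prop-2-enoate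
Product: 11 [(2R)-6-acetyl-7-hydroxy-2-methyl-2H-chromen-2-yl]methyl (E)-3-(4-acetoxy-3-methoxyphenyl)prop-2-enoate
Conditions: DDQ (2,3-dichloro-5,6-dicyano-1,4-benzoquinone, 1.5 equiv), 1,4-dioxane, 80 °C, dark
Reagents that add atoms: none
Why: Benzylic dehydrogenation by DDQ: hydride abstraction from C4 gives a cation stabilised by O1 and the C7 hydroxyl, and loss of a C3 proton gives the 2H-chromene, as is established for 6-acyl-7-hydroxy-2,2-dialkylchromans; C2 carries no hydrogen and is not touched, and the electron-poor acetoxycinnamate should be inert to the quinone.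

Step 7
Reactants: 11 [(2R)-6-acetyl-7-hydroxy-2-methyl-2H-chromen-2-yl]methyl (E)-3-(4-acetoxy-3-methoxyphenyl)prop-2-enoate
Product: 12 [(2R)-6-acetyl-7-hydroxy-2-methyl-2H-chromen-2-yl]methyl (E)-3-(4-hydroxy-3-methoxyphenyl)prop-2-enoate (target)
Conditions: pyrrolidine (3 equiv), CH2Cl2, 0 °C, dark; then aq. NH4Cl
Reagents that add atoms: none
Why: Chemoselective aminolysis of the aryl acetate: the phenyl ester is far more electrophilic than the alkyl cinnamate, so pyrrolidine at 0 °C should remove only the acetyl group, under non-acidic conditions in the dark that do not endanger the chromene, the E-alkene or the C2 stereocentre.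

**Compound list**

1 | 2,4-dihydroxybenzaldehyde | O=Cc1ccc(O)cc1O | starting material
2 | 5-acetyl-2,4-dihydroxybenzaldehyde | CC(=O)c1cc(C=O)c(O)cc1O | intermediate
3 | 1-[2,4-dihydroxy-5-(hydroxymethyl)phenyl]ethanone | CC(=O)c1cc(CO)c(O)cc1O | intermediate
4 | methallyl alcohol (2-methylprop-2-en-1-ol) | C=C(C)CO | starting material
5 | 4-acetyl-3-hydroxy-6-methylidenecyclohexa-2,4-dien-1-one (ortho-quinone methide) | C=C1C=C(C(C)=O)C(O)=CC1=O | intermediate (not isolated)
6 | (R)-1-[7-hydroxy-2-(hydroxymethyl)-2-methylchroman-6-yl]ethanone | OC[C@@]1(C)CCc2cc(C(C)=O)c(O)cc2O1 | intermediate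
7 | ferulic acid | COc1cc(/C=C/C(=O)O)ccc1O | starting material
8 | (E)-3-(4-acetoxy-3-methoxyphenyl)prop-2-enoic acid | COc1cc(/C=C/C(=O)O)ccc1OC(C)=O | intermediate
9 | (E)-3-(4-acetoxy-3-methoxyphenyl)prop-2-enoyl chloride | COc1cc(/C=C/C(Cl)=O)ccc1OC(C)=O | intermediate (not isolated)
10 | [(2R)-6-acetyl-7-hydroxy-2-methyl-3,4-dihydro-2H-chromen-2-yl]methyl (E)-3-(4-acetoxy-3-methoxyphenyl)prop-2-enoate | COc1cc(/C=C/C(=O)OC[C@@]2(C)CCc3cc(C(C)=O)c(O)cc3O2)ccc1OC(C)=O | intermediate
11 | [(2R)-6-acetyl-7-hydroxy-2-methyl-2H-chromen-2-yl]methyl (E)-3-(4-acetoxy-3-methoxyphenyl)prop-2-enoate | COc1cc(/C=C/C(=O)OC[C@@]2(C)C=Cc3cc(C(C)=O)c(O)cc3O2)ccc1OC(C)=O | intermediate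
12 | [(2R)-6-acetyl-7-hydroxy-2-methyl-2H-chromen-2-yl]methyl (E)-3-(4-hydroxy-3-methoxyphenyl)prop-2-enoate | COc1cc(/C=C/C(=O)OC[C@@]2(C)C=Cc3cc(C(C)=O)c(O)cc3O2)ccc1O | target

**Step count**

Total steps: 7. Longest linear sequence: 6 steps (steps 1, 2, 3, 5, 6, 7); the ferulic acid branch (step 4) joins at step 5.

**Steps most likely to fail**

Step 3 (proposed new method). Facial selectivity on the 1,1-dialkyl alkene may be poor, or ionisation of the primary benzylic alcohol by the phosphoric acid may be too slow, so that self-condensation of 3 wins. A more acidic N-triflyl phosphoramide on the TRIP backbone, as whichever enantiomer leads to the (2R)-chroman, would be the first adjustment. The fallback gives up catalytic enantiocontrol: starting from 3, the quinone methide is generated without a chiral catalyst (excess 4 in toluene, sealed tube, 160 °C, or diphenyl phosphate as an achiral acid) and trapped by 4 to give racemic 1-[7-hydroxy-2-(hydroxymethyl)-2-methylchroman-6-yl]ethanone F1. The enantiomers of F1 would then be separated by preparative chromatography on a polysaccharide chiral stationary phase, and the (R)-enantiomer is compound 6, where the route is rejoined.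

Step 6. Hydride abstraction from the acetyl-deactivated chroman may be sluggish, the free phenol may be oxidised by the quinone, or enantiopurity may erode through reversible electrocyclic ring opening of the chromene during prolonged heating. The fallback installs the alkene by bromination and elimination, starting from 10. The C7 phenol is acetylated (Ac2O, Et3N, cat. DMAP, CH2Cl2) to give [(2R)-7-acetoxy-6-acetyl-2-methyl-3,4-dihydro-2H-chromen-2-yl]methyl (E)-3-(4-acetoxy-3-methoxyphenyl)prop-2-enoate F2. Wohl–Ziegler bromination at benzylic C4 (NBS, azobisisobutyronitrile, PhCF3, 75 °C) gives [(2R)-7-acetoxy-6-acetyl-4-bromo-2-methyl-3,4-dihydro-2H-chromen-2-yl]methyl (E)-3-(4-acetoxy-3-methoxyphenyl)prop-2-enoate F3 as a mixture of C4 epimers. Elimination with DBU in THF at rt gives [(2R)-7-acetoxy-6-acetyl-2-methyl-2H-chromen-2-yl]methyl (E)-3-(4-acetoxy-3-methoxyphenyl)prop-2-enoate F4. Pyrrolidine (excess, CH2Cl2, 0 °C) then cleaves both aryl acetates and the route is rejoined at the target 12.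

Step 1. C-acylation of the formyl-deactivated ring may stall, or the aldehyde may be consumed in acid-mediated condensation at 90 °C. The fallback introduces the acetyl group by cross-coupling, starting from 1. Bromination at C5 (Br2, AcOH, rt) gives 5-bromo-2,4-dihydroxybenzaldehyde F5. Stille coupling with tributyl(1-ethoxyvinyl)stannane (PdCl2(PPh3)2, 1,4-dioxane, 100 °C) gives 5-(1-ethoxyvinyl)-2,4-dihydroxybenzaldehyde F6. Hydrolysis of the enol ether (aq. HCl, THF, rt) gives compound 2, where the route is rejoined.

**Further compounds**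

F1 | step 3 | racemic 1-[7-hydroxy-2-(hydroxymethyl)-2-methylchroman-6-yl]ethanone | OCC1(C)CCc2cc(C(C)=O)c(O)cc2O1
F2 | step 6 | [(2R)-7-acetoxy-6-acetyl-2-methyl-3,4-dihydro-2H-chromen-2-yl]methyl (E)-3-(4-acetoxy-3-methoxyphenyl)prop-2-enoate | COc1cc(/C=C/C(=O)OC[C@@]2(C)CCc3cc(C(C)=O)c(OC(C)=O)cc3O2)ccc1OC(C)=O
F3 | step 6 | [(2R)-7-acetoxy-6-acetyl-4-bromo-2-methyl-3,4-dihydro-2H-chromen-2-yl]methyl (E)-3-(4-acetoxy-3-methoxyphenyl)prop-2-enoate (C4 epimers) | COc1cc(/C=C/C(=O)OC[C@@]2(C)CC(Br)c3cc(C(C)=O)c(OC(C)=O)cc3O2)ccc1OC(C)=O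
F4 | step 6 | [(2R)-7-acetoxy-6-acetyl-2-methyl-2H-chromen-2-yl]methyl (E)-3-(4-acetoxy-3-methoxyphenyl)prop-2-enoate | COc1cc(/C=C/C(=O)OC[C@@]2(C)C=Cc3cc(C(C)=O)c(OC(C)=O)cc3O2)ccc1OC(C)=O
F5 | step 1 | 5-bromo-2,4-dihydroxybenzaldehyde | O=Cc1cc(Br)c(O)cc1O
F6 | step 1 | 5-(1-ethoxyvinyl)-2,4-dihydroxybenzaldehyde | CCOC(=C)c1cc(C=O)c(O)cc1O
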